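A direct plan would take both rings from one commercial arene, methyl 2,4-dihydroxy-3,6-dimethylbenzoate (A1): protection of the 4-OH, methylation of the chelated 2-OH and deprotection would give methyl 4-hydroxy-2-methoxy-3,6-dimethylbenzoate (A2).
One portion of A2 would receive its third C-methyl group by ortho-formylation and reduction, to give the phenol half. The other would be chlorinated and its ester cleaved to 3-chloro-4-hydroxy-6-methoxy-2,5-dimethylbenzoic acid (A3). The two halves would then be esterified.
Its weakest steps would be:
- The final esterification would join an acid flanked by CH3 and OCH3 to a phenol flanked by two CH3 groups, while A3 carries a free, more acidic phenol of its own. It would need extra protection or an unproven selective coupling, at the point where all material converges.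
- The protect–methylate–deprotect stretch would spend three operations to put one methyl group on the right oxygen and would build no skeleton.
- The formylation–reduction pair would spend two redox operations on one carbon, and cleaving a 2,6-disubstituted methyl benzoate would need forcing acid.

**Retrosynthetic overview**
Ring A (the methyl benzoate ring) and ring B (the chlorinated benzoyl ring, numbered C1 = acyl-bearing carbon, C4 = C–OH, C5 = C–CH3, C6 = C–OCH3) are both hexasubstituted benzenes with an ester carbon para to an oxygen and an OCH3/CH3 pair between them. A vinylketene carrying the ester on its α-carbon and 1-methoxyprop-1-yne would give exactly this pattern: the ring C–OH from the ketene C=O, the CH3 and OCH3 carbons from the alkyne.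
Ring A would be built first from an open-chain methyl 2-diazo-3-oxoalkenoate. Its new phenol would then be acylated by an unhindered acylketene, so the depside C–O bond exists before ring B does.
Ring B would be grown last on that aryl ester: photolysis of the aryl 2-diazo-3-oxopentenoate with the same alkyne would form its C4–C5, C6–C1 and C3–C4 bonds and leave one ring C–H (C3), which takes the chlorine.
The design contains no coupling of a hindered benzoic acid with a hindered phenol, no O-protection (OCH3 and OH arrive differentiated) and no C-methylation after ring formation.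

Key step: step 7

Remark: the target has no stereocentre; the E alkene of the tiglic acid-derived compounds is lost when ring A forms. 1-Methoxyprop-1-yne is assumed not to be a stock chemical and is made in step 1.

Step 1
Reactants: 1 2-chloro-1,1-dimethoxyethane
Product: 3 1-methoxyprop-1-yne, via sodium methoxyacetylide 2 (not isolated)
Conditions: NaNH2 (3.1 equiv), liq. NH3, −33 °C; then MeI (1.0 equiv), −33 °C; aqueous work-up, distillation
Reagents that add atoms: iodomethane, CI; sodium amide, [Na+].[NH2-] (its sodium stays only in 2)
Why: Twofold base-induced elimination (methanol, then HCl) from the chloroacetal gives the sodium alkoxyacetylide, which is C-methylated in the same flask (the standard route to 1-alkoxyalk-1-ynes); the methyl ether has no β-hydrogen, so the ynol ether cannot fragment by a retro-ene reaction when heated later.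

Step 2
Reactants: 4 tiglic acid, (E)-2-methylbut-2-enoic acid
Product: 6 methyl (E)-4-methyl-3-oxohex-4-enoate, via acyl imidazolide 5 (not isolated)
Conditions: CDI (1.1 equiv), THF, rt; then potassium methyl malonate (1.5 equiv), MgCl2 (1.5 equiv), Et3N, THF, rt to 45 °C; 1 M HCl
Reagents that add atoms: potassium methyl malonate, COC(=O)CC(=O)[O-].[K+]; 1,1'-carbonyldiimidazole, O=C(n1ccnc1)n1ccnc1 (its atoms stay only in 5)
Why: Masamune–Brooks decarboxylative Claisen condensation of the acyl imidazolide with the magnesium malonate half-ester; the trisubstituted enone is a poor Michael acceptor, so the E alkene survives.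

Step 3
Reactants: 6 methyl (E)-4-methyl-3-oxohex-4-enoate
Product: 7 methyl (E)-2-diazo-4-methyl-3-oxohex-4-enoate
Conditions: 4-acetamidobenzenesulfonyl azide (1.1 equiv), Et3N (1.5 equiv), MeCN, 0 °C to rt
Reagents that add atoms: 4-acetamidobenzenesulfonyl azide, CC(=O)Nc1ccc(cc1)S(=O)(=O)N=[N+]=[N-]
Why: Regitz diazo transfer to the active methylene group of a β-keto ester.

Step 4
Reactants: 7 methyl (E)-2-diazo-4-methyl-3-oxohex-4-enoate; 3 1-methoxyprop-1-yne (3 equiv)
Product: 10 methyl 4-hydroxy-2-methoxy-3,5,6-trimethylbenzoate, via vinylketene 8 (not isolated), via cyclobutenone 9 (not isolated)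
Conditions: hν (350–365 nm), ClCH2CH2Cl (0.02 M), rt; then 80 °C, sealed vessel
Reagents that add atoms: none
Why: Proposed new method: photochemical Wolff rearrangement of 7 (butenyl migration) should give the ester-substituted vinylketene 8, the polarised ynol ether 3 should add by [2+2] cycloaddition (its methyl-bearing carbon to the ketene carbonyl carbon) to cyclobutenone 9, and heating should drive 4π-electrocyclic opening, 6π-electrocyclic closure and tautomerisation to the hexasubstituted phenol; the closest known reaction type is the Danheiser benzannulation (photo-Wolff variant) of ester-free α-diazo enones with alkoxyalkynes, and the step also tests the key step on a substrate without the aryl ester.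

Step 5
Reactants: 11 Meldrum's acid (2,2-dimethyl-1,3-dioxane-4,6-dione); 12 methacryloyl chloride
Product: 13 5-(1-hydroxy-2-methylprop-2-en-1-ylidene)-2,2-dimethyl-1,3-dioxane-4,6-dione
Conditions: pyridine (2.2 equiv), CH2Cl2, −10 to 0 °C; cold 1 M HCl wash; used crude
Reagents that add atoms: none
Why: C-acylation of Meldrum's acid by the acid chloride (Oikawa–Yonemitsu type); the product is held as its hydrogen-bonded enol, and the α-methyl group slows conjugate addition to the methacryloyl unit.

Step 6
Reactants: 10 methyl 4-hydroxy-2-methoxy-3,5,6-trimethylbenzoate (1.0 equiv); 13 5-(1-hydroxy-2-methylprop-2-en-1-ylidene)-2,2-dimethyl-1,3-dioxane-4,6-dione (1.3 equiv)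
Product: 16 methyl 4-[(2-diazo-4-methyl-3-oxopent-4-enoyl)oxy]-2-methoxy-3,5,6-trimethylbenzoate, via acylketene 14 (not isolated), via aryl keto ester 15 (not isolated)
Conditions: toluene, 90 °C; then 0 °C, MeCN, 4-acetamidobenzenesulfonyl azide (1.2 equiv), Et3N (1.5 equiv), 0 °C to rt
Reagents that add atoms: 4-acetamidobenzenesulfonyl azide, CC(=O)Nc1ccc(cc1)S(=O)(=O)N=[N+]=[N-]
Why: Thermal fragmentation of the acyl Meldrum's acid (loss of acetone and CO2) gives acylketene 14, whose unhindered sp carbon is captured even by the 2,6-disubstituted phenol; Regitz diazo transfer in the same flask removes the active methylene group of the polymerisable enone keto ester 15 before it is concentrated.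

Step 7
Reactants: 16 methyl 4-[(2-diazo-4-methyl-3-oxopent-4-enoyl)oxy]-2-methoxy-3,5,6-trimethylbenzoate; 3 1-methoxyprop-1-yne (3 equiv)
Product: 19 methyl 4-[(4-hydroxy-2-methoxy-3,6-dimethylbenzoyl)oxy]-2-methoxy-3,5,6-trimethylbenzoate, via vinylketene 17 (not isolated), via cyclobutenone 18 (not isolated)
Conditions: hν (350–365 nm), ClCH2CH2Cl (0.02 M), rt; then 80 °C, sealed vessel
Reagents that add atoms: none
Why: Proposed new method: light of 350–365 nm should excite only the diazo keto ester (the ring A benzoate is transparent there, which avoids photo-Fries cleavage of the aryl ester) and trigger Wolff rearrangement with isopropenyl migration to the ester-substituted vinylketene 17; the polarised ynol ether 3 should then add by [2+2] cycloaddition, its methyl-bearing carbon bonding to the ketene carbonyl carbon (ring B C4–C5 and C6–C1), to give the 4-vinylcyclobutenone 18. On heating, 18 should undergo reversible 4π-electrocyclic opening to a dienylketene that closes ring B by thermal 6π-electrocyclisation (six-membered carbocycle, new bond C3–C4) and tautomerises to the phenol; no stereocentre is created. The closest known reaction type is the Danheiser benzannulation (photo-Wolff variant) of α-diazo enones with alkoxyalkynes, which has not been shown for 2-diazo-3-oxo esters; the Wolff rearrangement of such esters to alkoxycarbonylketenes and the [2+2] cycloadditions of those ketenes are known separately. The step needs regioselective ketene–alkyne union, which the donor oxygen of 3 secures and which places OCH3 ortho and OH para to the acyl carbon. It also needs closure through carbon and not through the ester oxygen: the aryl ester carbonyl is a poor heterodiene terminus, and only the carbocyclic path is driven forward by aromatisation. The excess of 3 and the high dilution should keep the ketene from acylating the product phenol.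

Step 8
Reactants: 19 methyl 4-[(4-hydroxy-2-methoxy-3,6-dimethylbenzoyl)oxy]-2-methoxy-3,5,6-trimethylbenzoate
Product: 20 methyl 4-[(3-chloro-4-hydroxy-6-methoxy-2,5-dimethylbenzoyl)oxy]-2-methoxy-3,5,6-trimethylbenzoate
Conditions: SO2Cl2 (1.05 equiv), CH2Cl2, 0 °C to rt, dark
Reagents that add atoms: sulfuryl chloride, ClS(Cl)(=O)=O
Why: Electrophilic aromatic chlorination at the only aromatic C–H of the molecule (ring B C3, ortho to OH and para to OCH3); ring A has no free position, and the ionic conditions spare the benzylic methyl groups and both esters.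

**Compound list**
1 | 2-chloro-1,1-dimethoxyethane | COC(CCl)OC | starting material
2 | sodium methoxyacetylide | [Na+].[C-]#COC | intermediate (not isolated)
3 | 1-methoxyprop-1-yne | CC#COC | intermediate
4 | tiglic acid, (E)-2-methylbut-2-enoic acid | C/C=C(\C)C(=O)O | starting material
5 | (E)-1-(1H-imidazol-1-yl)-2-methylbut-2-en-1-one | C/C=C(\C)C(=O)n1ccnc1 | intermediate (not isolated)
6 | methyl (E)-4-methyl-3-oxohex-4-enoate | COC(=O)CC(=O)/C(C)=C/C | intermediate
7 | methyl (E)-2-diazo-4-methyl-3-oxohex-4-enoate | COC(=O)C(=[N+]=[N-])C(=O)/C(C)=C/C | intermediate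
8 | methyl (E)-3-methyl-2-(oxomethylidene)pent-3-enoate | COC(=O)C(=C=O)/C(C)=C/C | intermediate (not isolated)
9 | methyl 1-[(E)-but-2-en-2-yl]-2-methoxy-3-methyl-4-oxocyclobut-2-ene-1-carboxylate (racemic) | COC(=O)C1(/C(C)=C/C)C(OC)=C(C)C1=O | intermediate (not isolated)
10 | methyl 4-hydroxy-2-methoxy-3,5,6-trimethylbenzoate | COC(=O)c1c(C)c(C)c(O)c(C)c1OC | intermediate
11 | Meldrum's acid, 2,2-dimethyl-1,3-dioxane-4,6-dione | CC1(C)OC(=O)CC(=O)O1 | starting material
12 | methacryloyl chloride | CC(=C)C(Cl)=O | starting material
13 | 5-(1-hydroxy-2-methylprop-2-en-1-ylidene)-2,2-dimethyl-1,3-dioxane-4,6-dione | CC(=C)C(O)=C1C(=O)OC(C)(C)OC1=O | intermediate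
14 | 4-methylpenta-1,4-diene-1,3-dione | CC(=C)C(=O)C=C=O | intermediate (not isolated)
15 | methyl 2-methoxy-3,5,6-trimethyl-4-[(4-methyl-3-oxopent-4-enoyl)oxy]benzoate | COC(=O)c1c(C)c(C)c(OC(=O)CC(=O)C(C)=C)c(C)c1OC | intermediate (not isolated)
16 | methyl 4-[(2-diazo-4-methyl-3-oxopent-4-enoyl)oxy]-2-methoxy-3,5,6-trimethylbenzoate | COC(=O)c1c(C)c(C)c(OC(=O)C(=[N+]=[N-])C(=O)C(C)=C)c(C)c1OC | intermediate
17 | methyl 2-methoxy-3,5,6-trimethyl-4-{[3-methyl-2-(oxomethylidene)but-3-enoyl]oxy}benzoate | COC(=O)c1c(C)c(C)c(OC(=O)C(=C=O)C(C)=C)c(C)c1OC | intermediate (not isolated)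
18 | methyl 2-methoxy-4-{[2-methoxy-3-methyl-4-oxo-1-(prop-1-en-2-yl)cyclobut-2-ene-1-carbonyl]oxy}-3,5,6-trimethylbenzoate (racemic) | COC(=O)c1c(C)c(C)c(OC(=O)C2(C(C)=C)C(OC)=C(C)C2=O)c(C)c1OC | intermediate (not isolated)
19 | methyl 4-[(4-hydroxy-2-methoxy-3,6-dimethylbenzoyl)oxy]-2-methoxy-3,5,6-trimethylbenzoate | COC(=O)c1c(C)c(C)c(OC(=O)c2c(C)cc(O)c(C)c2OC)c(C)c1OC | intermediate
20 | methyl 4-[(3-chloro-4-hydroxy-6-methoxy-2,5-dimethylbenzoyl)oxy]-2-methoxy-3,5,6-trimethylbenzoate | COC(=O)c1c(C)c(C)c(OC(=O)c2c(C)c(Cl)c(O)c(C)c2OC)c(C)c1OC | target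

**Step count and risks**
Total step count: 8. Longest linear sequence: 6 steps (steps 2, 3, 4, 6, 7, 8).

Steps most likely to fail:

1. Step 7 (proposed new method). The ketene–ynol ether adduct may close through the ester oxygen instead of carbon, the un-rearranged keto carbene may be captured by the alkyne, light may cleave the aryl ester, or the ketene may acylate the product phenol. The fallback uses known chemistry, sets out from phenol 10 and comes back at 19. Commercial A1 would be benzylated at the unchelated 4-OH (BnBr, K2CO3, acetone) to methyl 4-(benzyloxy)-2-hydroxy-3,6-dimethylbenzoate F1, methylated at the chelated OH (MeI, K2CO3, DMF, 60 °C) to methyl 4-(benzyloxy)-2-methoxy-3,6-dimethylbenzoate F2, and saponified (KOH, DMSO–H2O, 80 °C) to 4-(benzyloxy)-2-methoxy-3,6-dimethylbenzoic acid F3. Mixed-anhydride esterification of F3 with 10 (trifluoroacetic anhydride, toluene, rt) would give methyl 4-{[4-(benzyloxy)-2-methoxy-3,6-dimethylbenzoyl]oxy}-2-methoxy-3,5,6-trimethylbenzoate F4, and hydrogenolysis (H2, palladium on carbon, Pd/C, EtOAc) would return to 19.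

2. Step 4 (proposed new method). The same diversions of the ester-substituted ketene may occur (oxygen closure, carbene capture, acylation of the product). The fallback uses known chemistry, sets out from tiglic acid 4 and alkyne 3 and comes back at 10. Acid 4 would be converted with oxalyl chloride into (E)-2-methylbut-2-enoyl chloride F5 and with diazomethane into (E)-1-diazo-3-methylpent-3-en-2-one F6. The established benzannulation of this ester-free α-diazo enone with 3 (hν, then 80 °C) would give 3-methoxy-2,5,6-trimethylphenol F7. Bromination at its only free ring position (NBS, MeCN, 0 °C) would give 4-bromo-3-methoxy-2,5,6-trimethylphenol F8, and methoxycarbonylation (Pd(OAc)2, 1,3-bis(diphenylphosphino)propane, CO, MeOH, Et3N, 100 °C; oxidative addition to zerovalent palladium, CO insertion, methanolysis) would return to 10.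

3. Step 6. The enone keto ester may self-condense or polymerise by Michael addition before diazo transfer, or the acylketene may dimerise faster than the hindered phenol captures it. The fallback sets out from phenol 10 and comes back at 16. Acylation with bromoacetyl bromide (pyridine, CH2Cl2, 0 °C) would give methyl 4-[(bromoacetyl)oxy]-2-methoxy-3,5,6-trimethylbenzoate F9. N,N'-ditosylhydrazine and DBU (THF, 0 °C) would convert it into methyl 4-[(diazoacetyl)oxy]-2-methoxy-3,5,6-trimethylbenzoate F10. DBU-catalysed aldol-type addition of F10 to methacrolein would give methyl 4-[(2-diazo-3-hydroxy-4-methylpent-4-enoyl)oxy]-2-methoxy-3,5,6-trimethylbenzoate F11, and oxidation (IBX, DMSO, rt) would return to 16.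

Further compounds
F1 | step 7 | methyl 4-(benzyloxy)-2-hydroxy-3,6-dimethylbenzoate | COC(=O)c1c(C)cc(OCc2ccccc2)c(C)c1O
F2 | step 7 | methyl 4-(benzyloxy)-2-methoxy-3,6-dimethylbenzoate | COC(=O)c1c(C)cc(OCc2ccccc2)c(C)c1OC
F3 | step 7 | 4-(benzyloxy)-2-methoxy-3,6-dimethylbenzoic acid | OC(=O)c1c(C)cc(OCc2ccccc2)c(C)c1OC
F4 | step 7 | methyl 4-{[4-(benzyloxy)-2-methoxy-3,6-dimethylbenzoyl]oxy}-2-methoxy-3,5,6-trimethylbenzoate | COC(=O)c1c(C)c(C)c(OC(=O)c2c(C)cc(OCc3ccccc3)c(C)c2OC)c(C)c1OC
F5 | step 4 | (E)-2-methylbut-2-enoyl chloride | C/C=C(\C)C(Cl)=O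
F6 | step 4 | (E)-1-diazo-3-methylpent-3-en-2-one | C/C=C(\C)C(=O)C=[N+]=[N-]
F7 | step 4 | 3-methoxy-2,5,6-trimethylphenol | COc1cc(C)c(C)c(O)c1C
F8 | step 4 | 4-bromo-3-methoxy-2,5,6-trimethylphenol | COc1c(Br)c(C)c(C)c(O)c1C
F9 | step 6 | methyl 4-[(bromoacetyl)oxy]-2-methoxy-3,5,6-trimethylbenzoate | COC(=O)c1c(C)c(C)c(OC(=O)CBr)c(C)c1OC
F10 | step 6 | methyl 4-[(diazoacetyl)oxy]-2-methoxy-3,5,6-trimethylbenzoate | COC(=O)c1c(C)c(C)c(OC(=O)C=[N+]=[N-])c(C)c1OC
F11 | step 6 | methyl 4-[(2-diazo-3-hydroxy-4-methylpent-4-enoyl)oxy]-2-methoxy-3,5,6-trimethylbenzoate (racemic) | COC(=O)c1c(C)c(C)c(OC(=O)C(=[N+]=[N-])C(O)C(C)=C)c(C)c1OC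
A1 | direct plan | methyl 2,4-dihydroxy-3,6-dimethylbenzoate | COC(=O)c1c(C)cc(O)c(C)c1O
A2 | direct plan | methyl 4-hydroxy-2-methoxy-3,6-dimethylbenzoate | COC(=O)c1c(C)cc(O)c(C)c1OC
A3 | direct plan | 3-chloro-4-hydroxy-6-methoxy-2,5-dimethylbenzoic acid | OC(=O)c1c(C)c(Cl)c(O)c(C)c1OC
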